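The route rests on cutting the bond between C2 of the 5,7-dihydroxychromone and C6 of the 2,2-dimethylchromene. The key step exploits the C2–H of the pyranone ring (ring C) of a 2-unsubstituted chromone. Bonded to O1 and β to the C4 carbonyl, it is the most acidic C–H present. A zinc amide metalates it in the flask. In the same operation a Negishi coupling joins it to the C6–Cl bond of the complete 8-(chromen-8-yl)apigenin, so the chromone needs no handle. That chloride arises from 8-bromo-6-chlorochromene by bromine-selective lithiation, zincation and coupling with 8-iodoapigenin tris-MOM ether. One acid treatment finally frees all five phenols.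

Key step: step 7

Assumption: the target SMILES carries no stereodescriptor and the molecule has no stereocenter. The biaryl axis between chromene C8 and apigenin C8 is taken as configurationally undefined, so nothing has to be controlled.

Step 1
Reactants: 1 apigenin
Product: 2 5,7-bis(methoxymethoxy)-2-[4-(methoxymethoxy)phenyl]-4H-chromen-4-one
Conditions: NaH (4 equiv), MOMCl (4 equiv), DMF, 0 °C to rt
Reagents that add atoms: chloromethyl methyl ether (MOMCl), COCCl
Why: Williamson-type O-alkylation, in which NaH turns all three phenols, the chelated 5-OH included, into phenoxides that the hard electrophile MOMCl captures on oxygen.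

Step 2
Reactants: 2 5,7-bis(methoxymethoxy)-2-[4-(methoxymethoxy)phenyl]-4H-chromen-4-one
Product: 3 8-iodo-5,7-bis(methoxymethoxy)-2-[4-(methoxymethoxy)phenyl]-4H-chromen-4-one
Conditions: NIS (1.1 equiv), DMF, rt to 50 °C, dark
Reagents that add atoms: N-iodosuccinimide (NIS), O=C1CCC(=O)N1I
Why: Electrophilic aromatic iodination, in which ring A is the most electron-rich ring and C8 (ortho to 7-OMOM and O1, para to 5-OMOM) is less crowded than C6 between two freely rotating MOM ethers, while the neutral medium spares the acetals.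

Step 3
Reactants: 4 2-bromo-4-chlorophenol; 5 3-chloro-3-methylbut-1-yne
Product: 6 2-bromo-4-chloro-1-[(2-methylbut-3-yn-2-yl)oxy]benzene
Conditions: K2CO3 (2 equiv), KI (cat.), CuI (cat.), acetone, reflux
Reagents that add atoms: none
Why: Copper-assisted propargylic O-alkylation of the Williamson type is the standard entry to aryl 1,1-dimethylpropargyl ethers and leaves both aryl halides untouched.

Step 4
Reactants: 6 2-bromo-4-chloro-1-[(2-methylbut-3-yn-2-yl)oxy]benzene
Product: 9 8-bromo-6-chloro-2,2-dimethyl-2H-chromene, via allenylphenol 7 (not isolated), via ortho-quinone methide 8 (not isolated)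
Conditions: N,N-diethylaniline, 200 °C
Reagents that add atoms: none
Why: Aromatic propargyl Claisen rearrangement to the only free ortho carbon, enolisation to 7, 1,5-hydrogen shift to 8 and oxa-6π electrocyclisation should close the pyran ring, the gem-dimethyl group speeding the sigmatropic step.

Step 5
Reactants: 9 8-bromo-6-chloro-2,2-dimethyl-2H-chromene; 3 8-iodo-5,7-bis(methoxymethoxy)-2-[4-(methoxymethoxy)phenyl]-4H-chromen-4-one
Product: 12 8-(6-chloro-2,2-dimethyl-2H-chromen-8-yl)-5,7-bis(methoxymethoxy)-2-[4-(methoxymethoxy)phenyl]-4H-chromen-4-one, via aryllithium 10 (not isolated), via arylzinc chloride 11 (not isolated)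
Conditions: 9 (1.3 equiv), n-BuLi, THF, −78 °C; ZnCl2, −78 °C to rt; then 3 (1.0 equiv), Pd(PPh3)4 (5 mol %), THF, 60 °C
Reagents that add atoms: none
Why: Bromine–lithium exchange is far faster than chlorine–lithium exchange, zinc gives a nucleophile that ignores the flavone carbonyl, and the Negishi coupling with Pd(PPh3)4 engages only the carbon–iodine bond of 3 while the electron-rich aryl chloride stays intact.

Step 6
Reactants: 13 5,7-dihydroxy-4H-chromen-4-one
Product: 14 5,7-bis(methoxymethoxy)-4H-chromen-4-one
Conditions: NaH (3 equiv), MOMCl (3 equiv), DMF, 0 °C to rt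
Reagents that add atoms: chloromethyl methyl ether (MOMCl), COCCl
Why: Williamson-type O-alkylation under a non-nucleophilic base protects both phenols without opening the 2-unsubstituted pyranone ring.

Step 7
Reactants: 14 5,7-bis(methoxymethoxy)-4H-chromen-4-one; 12 8-(6-chloro-2,2-dimethyl-2H-chromen-8-yl)-5,7-bis(methoxymethoxy)-2-[4-(methoxymethoxy)phenyl]-4H-chromen-4-one
Product: 16 8-{6-[5,7-bis(methoxymethoxy)-4-oxo-4H-chromen-2-yl]-2,2-dimethyl-2H-chromen-8-yl}-5,7-bis(methoxymethoxy)-2-[4-(methoxymethoxy)phenyl]-4H-chromen-4-one, via chromon-2-ylzinc chloride 15 (not isolated)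
Conditions: 14 (1.5 equiv), TMPZnCl·LiCl (1.4 equiv), THF, 25 °C; then 12 (1.0 equiv), Pd(OAc)2 (5 mol %), XPhos (10 mol %), THF, 60 °C
Reagents that add atoms: none
Why: TMPZnCl·LiCl removes the C2–H of ring C of 14, the most acidic C–H because the sp2 carbanion is bonded to O1 and lies β to the C4 carbonyl, and the covalent carbon–zinc bond of 15 prevents ring opening or self-addition. Zerovalent palladium, formed from Pd(OAc)2 and XPhos, inserts into the single carbon–chlorine bond of 12, and transmetalation with 15 followed by reductive elimination forges the bond between chromone C2 and chromene C6. The closest known reaction type is the C–H zincation of chromones at C2 followed by Negishi cross-coupling, combined with the dialkylbiarylphosphine-enabled Negishi coupling of aryl chlorides. No ring is closed and no stereocenter is formed. The step needs site selectivity for C2 over C3 and over H6 and H8 of ring A: leaving out any added Lewis acid (MgCl2, BF3·OEt2) keeps the base from being delivered by the carbonyl oxygen to C3, and the mild zinc amide does not metalate alkoxyarenes at 25 °C. It also needs chemoselectivity within 12, secured because the base is used in deficit to 14 so that none is left for the flavone C3–H, and because the carbonyl, the MOM acetals and the chromene alkene are inert to organozinc reagents.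

Step 8
Reactants: 16 8-{6-[5,7-bis(methoxymethoxy)-4-oxo-4H-chromen-2-yl]-2,2-dimethyl-2H-chromen-8-yl}-5,7-bis(methoxymethoxy)-2-[4-(methoxymethoxy)phenyl]-4H-chromen-4-one
Product: 17 8-[6-(5,7-dihydroxy-4-oxo-4H-chromen-2-yl)-2,2-dimethyl-2H-chromen-8-yl]-5,7-dihydroxy-2-(4-hydroxyphenyl)-4H-chromen-4-one (CNP0135272.0)
Conditions: conc. aq. HCl (cat.), MeOH–THF 1:1, 50 °C
Reagents that add atoms: none
Why: Acid-catalysed acetal exchange (MOM cleavage) with methanol as acceptor should free all five phenols, while the chromene C3=C4 alkene, on a ring that bears the electron-withdrawing chromonyl group, is protonated too slowly at this acidity to interfere.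

Compound list
1 | apigenin | O=c1cc(-c2ccc(O)cc2)oc2cc(O)cc(O)c12 | starting material
2 | 5,7-bis(methoxymethoxy)-2-[4-(methoxymethoxy)phenyl]-4H-chromen-4-one | COCOc1ccc(cc1)-c1cc(=O)c2c(OCOC)cc(OCOC)cc2o1 | intermediate
3 | 8-iodo-5,7-bis(methoxymethoxy)-2-[4-(methoxymethoxy)phenyl]-4H-chromen-4-one | COCOc1ccc(cc1)-c1cc(=O)c2c(OCOC)cc(OCOC)c(I)c2o1 | intermediate
4 | 2-bromo-4-chlorophenol | Oc1ccc(Cl)cc1Br | starting material
5 | 3-chloro-3-methylbut-1-yne | C#CC(C)(C)Cl | starting material
6 | 2-bromo-4-chloro-1-[(2-methylbut-3-yn-2-yl)oxy]benzene | C#CC(C)(C)Oc1ccc(Cl)cc1Br | intermediate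
7 | 2-bromo-4-chloro-6-(3-methylbuta-1,2-dien-1-yl)phenol (allenylphenol, not isolated) | CC(C)=C=Cc1cc(Cl)cc(Br)c1O | intermediate
8 | 2-bromo-4-chloro-6-(3-methylbut-2-en-1-ylidene)cyclohexa-2,4-dien-1-one, vinyl group cis to the carbonyl (ortho-quinone methide, not isolated) | CC(C)=C/C=C1/C=C(Cl)C=C(Br)C1=O | intermediate
9 | 8-bromo-6-chloro-2,2-dimethyl-2H-chromene | CC1(C)C=Cc2cc(Cl)cc(Br)c2O1 | intermediate
10 | (6-chloro-2,2-dimethyl-2H-chromen-8-yl)lithium (not isolated) | CC1(C)C=Cc2cc(Cl)cc([Li])c2O1 | intermediate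
11 | (6-chloro-2,2-dimethyl-2H-chromen-8-yl)zinc chloride (not isolated) | CC1(C)C=Cc2cc(Cl)cc([Zn]Cl)c2O1 | intermediate
12 | 8-(6-chloro-2,2-dimethyl-2H-chromen-8-yl)-5,7-bis(methoxymethoxy)-2-[4-(methoxymethoxy)phenyl]-4H-chromen-4-one | CC1(C)C=Cc2cc(Cl)cc(-c3c(OCOC)cc(OCOC)c4c(=O)cc(-c5ccc(OCOC)cc5)oc34)c2O1 | intermediate
13 | 5,7-dihydroxy-4H-chromen-4-one | O=c1ccoc2cc(O)cc(O)c12 | starting material
14 | 5,7-bis(methoxymethoxy)-4H-chromen-4-one | COCOc1cc(OCOC)c2c(=O)ccoc2c1 | intermediate
15 | [5,7-bis(methoxymethoxy)-4-oxo-4H-chromen-2-yl]zinc chloride (not isolated) | COCOc1cc(OCOC)c2c(=O)cc([Zn]Cl)oc2c1 | intermediate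
16 | 8-{6-[5,7-bis(methoxymethoxy)-4-oxo-4H-chromen-2-yl]-2,2-dimethyl-2H-chromen-8-yl}-5,7-bis(methoxymethoxy)-2-[4-(methoxymethoxy)phenyl]-4H-chromen-4-one | CC1(C)C=Cc2cc(-c3cc(=O)c4c(OCOC)cc(OCOC)cc4o3)cc(-c3c(OCOC)cc(OCOC)c4c(=O)cc(-c5ccc(OCOC)cc5)oc34)c2O1 | intermediate
17 | 8-[6-(5,7-dihydroxy-4-oxo-4H-chromen-2-yl)-2,2-dimethyl-2H-chromen-8-yl]-5,7-dihydroxy-2-(4-hydroxyphenyl)-4H-chromen-4-one (CNP0135272.0) | CC1(C)C=Cc2cc(-c3cc(=O)c4c(O)cc(O)cc4o3)cc(-c3c(O)cc(O)c4c(=O)cc(-c5ccc(O)cc5)oc34)c2O1 | target

Total step count: 8. Longest linear sequence: 5 steps (steps 3, 4, 5, 7, 8). The apigenin branch, steps 1, 2, 5, 7, 8, is equally long.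

Steps most likely to fail

Step 7. Oxidative addition of zerovalent palladium into the electron-rich carbon–chlorine bond may be slow. Meanwhile the zinc species could decay by protonation or homocoupling at the temperature required. The fallback reverses the polarity of the union. It sets out from 12 and 14 and comes back at 16.
- Miyaura borylation of 12 (B2pin2, Pd2(dba)3, XPhos, KOAc, dioxane, 100 °C) should give the 6-pinacolboronate of the biaryl F1.
- Compound 15, made from 14 as in step 7, is quenched with I2 to give 2-iodo-5,7-bis(methoxymethoxy)-4H-chromen-4-one F2. This vinylogous acyl iodide should add to zerovalent palladium already near room temperature.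
- Suzuki–Miyaura coupling of the two (Pd(PPh3)4, K3PO4, dioxane–water 10:1, 50 °C) forms the same bond and delivers 16.

Step 5. Transmetalation and reductive elimination at the axis with three ortho substituents may be slow. Reductive loss of iodine from the flavone and homocoupling of the zinc reagent could then take over. The fallback replaces the in-flask zinc nucleophile by an isolated, purified boron nucleophile, the pairing established for the 3′–8″ biflavone linkage. It sets out from 9 and comes back at 12.
- Aryllithium 10, made from 9 with n-BuLi, is quenched with 2-isopropoxy-4,4,5,5-tetramethyl-1,3,2-dioxaborolane to give 2-(6-chloro-2,2-dimethyl-2H-chromen-8-yl)-4,4,5,5-tetramethyl-1,3,2-dioxaborolane F3.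
- Suzuki–Miyaura coupling with 3 (PdCl2(dppf), K3PO4, dioxane–water, 90 °C) should give 12 with the chloride intact.

Step 8. Acid-catalysed addition of methanol or chloride across the chromene C3=C4 alkene may compete with the slower cleavage of the 7- and 4′-MOM ethers. The fallback avoids any Brønsted acid by a two-stage change of protecting group. It sets out from 16 and comes back at 17.
- TMSOTf and 2,2′-bipyridyl in MeCN (0 °C to rt) should convert the five aryl MOM ethers into the pentakis(trimethylsilyl) ether of the target F4.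
- Neutral hydrolysis with water then releases 17.

Further compounds
F1 | step 7 | 5,7-bis(methoxymethoxy)-2-[4-(methoxymethoxy)phenyl]-8-[2,2-dimethyl-6-(4,4,5,5-tetramethyl-1,3,2-dioxaborolan-2-yl)-2H-chromen-8-yl]-4H-chromen-4-one | CC1(C)C=Cc2cc(B3OC(C)(C)C(C)(C)O3)cc(-c3c(OCOC)cc(OCOC)c4c(=O)cc(-c5ccc(OCOC)cc5)oc34)c2O1
F2 | step 7 | 2-iodo-5,7-bis(methoxymethoxy)-4H-chromen-4-one | COCOc1cc(OCOC)c2c(=O)cc(I)oc2c1
F3 | step 5 | 2-(6-chloro-2,2-dimethyl-2H-chromen-8-yl)-4,4,5,5-tetramethyl-1,3,2-dioxaborolane | CC1(C)C=Cc2cc(Cl)cc(B3OC(C)(C)C(C)(C)O3)c2O1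
F4 | step 8 | pentakis(trimethylsilyl) ether of the target | CC1(C)C=Cc2cc(-c3cc(=O)c4c(O[Si](C)(C)C)cc(O[Si](C)(C)C)cc4o3)cc(-c3c(O[Si](C)(C)C)cc(O[Si](C)(C)C)c4c(=O)cc(-c5ccc(O[Si](C)(C)C)cc5)oc34)c2O1
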